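## Retrosynthetic overview

1. The acrylic acid comes from a C2 ethynyl group by Markovnikov hydrocarboxylation; the alkyne comes from a C2 hydroxymethyl group, which is C6 of D-glucal.
2. The side chain is cut between its first and second carbon: a ring–CH2–sulfonyl carbanion plus (2E,6E)-farnesyl bromide, then desulfonylation.
3. The C5–CH2 bond and the C5 configuration come from a decarboxylative Claisen [3,3] rearrangement of the C3 tosylacetate of a 2,3-trans 3,6-dihydro-2H-pyran-3-ol. The shift is suprafacial, so the bought C3–O centre is traded for C5, trans to C2.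
4. That ester comes from D-glucal by acylation and reductive Ferrier rearrangement. The oxane is the only ring and is bought with the sugar, so no ring is formed in the route.

Assumption: ring atoms of every intermediate carry the numbers of the target oxane (O1, C2 with the one-carbon or acrylic unit, C5 with the side chain); compounds 1, 2, 10, 15 and 18 are bought.

## Route

Step 1
Reactants: 1 D-glucal; 2 (4-methylphenyl)sulfonylacetic acid
Product: 3 3,4,6-tri-O-[(4-methylphenyl)sulfonylacetyl]-D-glucal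
Conditions: 2 (3.3 equiv), DIC (N,N'-diisopropylcarbodiimide, 3.3 equiv), DMAP (10 mol %), CH2Cl2/THF, 0 °C to rt
Reagents that add atoms: (4-methylphenyl)sulfonylacetic acid, Cc1ccc(cc1)S(=O)(=O)CC(=O)O
Why: Steglich-type carbodiimide esterification of all three hydroxyls with the activated acid; no stereocentre is touched.

Step 2
Reactants: 3 tri-ester of D-glucal
Product: 4 [(2R,3S)-3-{[(4-methylphenyl)sulfonyl]acetoxy}-3,6-dihydro-2H-pyran-2-yl]methyl (4-methylphenyl)sulfonylacetate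
Conditions: Et3SiH (1.5 equiv), BF3·OEt2 (1.1 equiv), CH2Cl2, −20 to 0 °C
Reagents that add atoms: none
Why: Reductive Ferrier rearrangement: the allylic ester next to the enol ether ionises and hydride is delivered to the anomeric carbon, moving the alkene to C4=C5. The two sugar stereocentres (now C2 and C3, trans) are untouched.

Step 3
Reactants: 4 bis(sulfonylacetate)
Product: 8 [(2S,5R)-5-{[(4-methylphenyl)sulfonyl]methyl}-5,6-dihydro-2H-pyran-2-yl]methanol, via silyl ketene acetal 5 (not isolated), via rearranged silyl ester 6 (not isolated), via sulfone ester 7 (not isolated)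
Conditions: BSA (N,O-bis(trimethylsilyl)acetamide, 1.0 equiv), KOAc (10 mol %), toluene, 110 °C; then K2CO3 (0.3 equiv), MeOH, rt
Reagents that add atoms: none
Why: Decarboxylative Claisen rearrangement: the ketene acetal of the C3 ester undergoes a suprafacial [3,3] shift, so the new C5–C bond forms on the face the C3–O bond occupied, trans to the C2 substituent. Acetate-induced desilylation and loss of CO2 leave the CH2–sulfone, and methanolysis frees the primary alcohol. The change of the C2 descriptor from R to S is formal only.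

Step 4
Reactants: 8 dihydropyranyl sulfone alcohol
Product: 9 [(2S,5R)-5-{[(4-methylphenyl)sulfonyl]methyl}oxan-2-yl]methanol
Conditions: H2 (1 atm), PtO2 (5 mol %), EtOAc, rt
Reagents that add atoms: none
Why: Catalytic hydrogenation of the only C=C, done before the polyene is attached so no chemoselectivity is needed; platinum keeps allylic C–O hydrogenolysis and alkene migration low.

Step 5
Reactants: 9 saturated sulfone alcohol; 10 (2E,6E)-farnesyl bromide
Product: 12 [(2S,5R)-5-[(3E,7E)-4,8,12-trimethyl-1-(4-methylbenzenesulfonyl)trideca-3,7,11-trien-1-yl]oxan-2-yl]methanol (both epimers at the sulfonyl-bearing carbon), via dilithio dianion 11 (not isolated)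
Conditions: n-BuLi (2.1 equiv), THF, −78 °C; then 10 (1.1 equiv), −78 to −20 °C
Reagents that add atoms: (2E,6E)-farnesyl bromide, BrC/C=C(\C)CC/C=C(\C)CCC=C(C)C
Why: Biellmann-type alkylation: the α-sulfonyl carbanion displaces the primary allylic bromide by SN2 with retention of both E alkenes, while the lithium alkoxide stays unreactive. The new sulfonyl-bearing centre is temporary and is removed in step 6.

Step 6
Reactants: 12 alkylated sulfone
Product: 13 [(2S,5R)-5-[(3E,7E)-4,8,12-trimethyltrideca-3,7,11-trien-1-yl]oxan-2-yl]methanol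
Conditions: 6% Na/Hg, Na2HPO4, MeOH/THF, −20 °C to rt
Reagents that add atoms: none
Why: Reductive desulfonylation by electron transfer; the sulfone is homoallylic, so the alkenes neither migrate nor isomerise.

Step 7
Reactants: 13 primary alcohol
Product: 14 (2S,5R)-5-[(3E,7E)-4,8,12-trimethyltrideca-3,7,11-trien-1-yl]oxane-2-carbaldehyde
Conditions: TEMPO (10 mol %), PhI(OAc)2 (1.2 equiv), CH2Cl2, rt
Reagents that add atoms: none
Why: Oxoammonium-mediated oxidation stops at the aldehyde and leaves trisubstituted alkenes alone.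

Step 8
Reactants: 14 aldehyde; 15 dimethyl (1-diazo-2-oxopropyl)phosphonate
Product: 17 (2S,5R)-2-ethynyl-5-[(3E,7E)-4,8,12-trimethyltrideca-3,7,11-trien-1-yl]oxane, via diazoalkene 16 (not isolated)
Conditions: 15 (1.3 equiv), K2CO3 (2.0 equiv), MeOH, 0 °C to rt
Reagents that add atoms: dimethyl (1-diazo-2-oxopropyl)phosphonate, COP(=O)(OC)C(=[N+]=[N-])C(C)=O
Why: Seyferth–Gilbert homologation in the Ohira–Bestmann form; any base-induced epimerisation at C2 would favour the desired 2,5-trans diequatorial aldehyde.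

Step 9
Reactants: 17 terminal alkyne; 18 formic acid
Product: 19 2-[(2S,5R)-5-[(3E,7E)-4,8,12-trimethyltrideca-3,7,11-trien-1-yl]oxan-2-yl]prop-2-enoic acid
Conditions: Pd(OAc)2 (5 mol %), Xantphos (10 mol %), HCO2H (2.0 equiv), Ac2O (20 mol %), toluene, 80 °C
Reagents that add atoms: formic acid, O=CO
Why: Palladium-hydride hydrocarboxylation with formic acid as the CO source; Markovnikov insertion puts the carboxyl on the internal alkyne carbon and gives the 2-substituted acrylic acid directly, with no stereocentre involved.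

## Compound list

1 | D-glucal, (2R,3S,4R)-2-(hydroxymethyl)-3,4-dihydro-2H-pyran-3,4-diol | OC[C@H]1OC=C[C@@H](O)[C@@H]1O | starting material
2 | (4-methylphenyl)sulfonylacetic acid | Cc1ccc(cc1)S(=O)(=O)CC(=O)O | starting material
3 | 3,4,6-tri-O-[(4-methylphenyl)sulfonylacetyl]-D-glucal | Cc1ccc(cc1)S(=O)(=O)CC(=O)OC[C@H]2OC=C[C@@H](OC(=O)CS(=O)(=O)c3ccc(C)cc3)[C@@H]2OC(=O)CS(=O)(=O)c4ccc(C)cc4 | intermediate
4 | [(2R,3S)-3-{[(4-methylphenyl)sulfonyl]acetoxy}-3,6-dihydro-2H-pyran-2-yl]methyl (4-methylphenyl)sulfonylacetate | Cc1ccc(cc1)S(=O)(=O)CC(=O)OC[C@H]2OCC=C[C@@H]2OC(=O)CS(=O)(=O)c3ccc(C)cc3 | intermediate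
5 | trimethylsilyl ketene acetal of the C3 ester of 4 | Cc1ccc(cc1)S(=O)(=O)CC(=O)OC[C@H]2OCC=C[C@@H]2OC(O[Si](C)(C)C)=CS(=O)(=O)c3ccc(C)cc3 | intermediate
6 | trimethylsilyl 2-[(2S,5R)-2-({[(4-methylphenyl)sulfonylacetyl]oxy}methyl)-5,6-dihydro-2H-pyran-5-yl]-2-[(4-methylphenyl)sulfonyl]acetate | Cc1ccc(cc1)S(=O)(=O)CC(=O)OC[C@@H]2C=C[C@@H](C(C(=O)O[Si](C)(C)C)S(=O)(=O)c3ccc(C)cc3)CO2 | intermediate
7 | [(2S,5R)-5-{[(4-methylphenyl)sulfonyl]methyl}-5,6-dihydro-2H-pyran-2-yl]methyl (4-methylphenyl)sulfonylacetate | Cc1ccc(cc1)S(=O)(=O)CC(=O)OC[C@@H]2C=C[C@@H](CS(=O)(=O)c3ccc(C)cc3)CO2 | intermediate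
8 | [(2S,5R)-5-{[(4-methylphenyl)sulfonyl]methyl}-5,6-dihydro-2H-pyran-2-yl]methanol | OC[C@@H]1C=C[C@@H](CS(=O)(=O)c2ccc(C)cc2)CO1 | intermediate
9 | [(2S,5R)-5-{[(4-methylphenyl)sulfonyl]methyl}oxan-2-yl]methanol | OC[C@@H]1CC[C@@H](CS(=O)(=O)c2ccc(C)cc2)CO1 | intermediate
10 | (2E,6E)-farnesyl bromide, (2E,6E)-1-bromo-3,7,11-trimethyldodeca-2,6,10-triene | BrC/C=C(\C)CC/C=C(\C)CCC=C(C)C | starting material
11 | dilithio derivative of 9 (lithium alkoxide, α-sulfonyl carbanion) | [Li]OC[C@@H]1CC[C@@H](C([Li])S(=O)(=O)c2ccc(C)cc2)CO1 | intermediate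
12 | [(2S,5R)-5-[(3E,7E)-4,8,12-trimethyl-1-(4-methylbenzenesulfonyl)trideca-3,7,11-trien-1-yl]oxan-2-yl]methanol | OC[C@@H]1CC[C@@H](C(C/C=C(\C)CC/C=C(\C)CCC=C(C)C)S(=O)(=O)c2ccc(C)cc2)CO1 | intermediate
13 | [(2S,5R)-5-[(3E,7E)-4,8,12-trimethyltrideca-3,7,11-trien-1-yl]oxan-2-yl]methanol | OC[C@@H]1CC[C@@H](CC/C=C(\C)CC/C=C(\C)CCC=C(C)C)CO1 | intermediate
14 | (2S,5R)-5-[(3E,7E)-4,8,12-trimethyltrideca-3,7,11-trien-1-yl]oxane-2-carbaldehyde | O=C[C@@H]1CC[C@@H](CC/C=C(\C)CC/C=C(\C)CCC=C(C)C)CO1 | intermediate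
15 | dimethyl (1-diazo-2-oxopropyl)phosphonate | COP(=O)(OC)C(=[N+]=[N-])C(C)=O | starting material
16 | (2S,5R)-2-(2-diazoethenyl)-5-[(3E,7E)-4,8,12-trimethyltrideca-3,7,11-trien-1-yl]oxane | [N-]=[N+]=C=C[C@@H]1CC[C@@H](CC/C=C(\C)CC/C=C(\C)CCC=C(C)C)CO1 | intermediate
17 | (2S,5R)-2-ethynyl-5-[(3E,7E)-4,8,12-trimethyltrideca-3,7,11-trien-1-yl]oxane | C#C[C@@H]1CC[C@@H](CC/C=C(\C)CC/C=C(\C)CCC=C(C)C)CO1 | intermediate
18 | formic acid | O=CO | starting material
19 | 2-[(2S,5R)-5-[(3E,7E)-4,8,12-trimethyltrideca-3,7,11-trien-1-yl]oxan-2-yl]prop-2-enoic acid | C=C(C(=O)O)[C@@H]1CC[C@@H](CC/C=C(\C)CC/C=C(\C)CCC=C(C)C)CO1 | target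

## Step count and risks

Total step count: 9. Longest linear sequence: 9 (fully linear from D-glucal).

Steps most likely to fail:

Step 3 (decarboxylative Claisen on the bis-ester). The [3,3] shift in the dihydropyran may be sluggish, and the second sulfonylacetate is an untested spectator. The fallback makes the same C5–C bond by a Wittig–Still [2,3] rearrangement. It sets out from 4: K2CO3 in MeOH cleaves both esters to (2R,3S)-2-(hydroxymethyl)-3,6-dihydro-2H-pyran-3-ol F1. TBSCl and imidazole silylate the primary hydroxyl to give the silyl ether F2. KH and Bu3SnCH2I give the stannylmethyl ether F3. n-BuLi in THF at −78 °C effects tin–lithium exchange and a suprafacial [2,3] shift to the 2,5-trans homoallylic alcohol F4. I2, PPh3 and imidazole give the iodide F5, and sodium 4-methylbenzenesulfinate in DMF gives the silylated sulfone F6. TBAF then removes the silyl group, and the route is rejoined at 8.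

Step 5 (alkylation of the unprotected dianion). O-alkylation or poor dianion solubility could lower the yield. The fallback gives up the protecting-group-free plan and alkylates a monoanion. It sets out from 9: TBSCl and imidazole give the silyl ether F7. n-BuLi (1.05 equiv) then 10 gives the alkylated sulfone F8. Na/Hg with Na2HPO4 in MeOH gives the desulfonylated silyl ether F9, and TBAF returns the route at 13.

Step 9 (hydrocarboxylation). The branched-to-linear ratio on an α-alkoxy-branched alkyne and the tolerance of the polyene to palladium hydride and formic acid are uncertain. The fallback fixes the regiochemistry by hydrometalation instead. It sets out from 17: Bu3SnH with Mo(CO)3(CNtBu)3 (propargylic-oxygen-directed α-hydrostannation) gives the 1-stannylvinyl compound F10. I2 in CH2Cl2 at −78 to 0 °C gives the 1-iodovinyl compound F11. Hydroxycarbonylation with Pd(OAc)2, PPh3, CO (1 atm), H2O and Et3N in DMF then gives the acid, and the route is rejoined at 19.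

## Further compounds

F1 | step 3 | (2R,3S)-2-(hydroxymethyl)-3,6-dihydro-2H-pyran-3-ol | OC[C@H]1OCC=C[C@@H]1O
F2 | step 3 | (2R,3S)-2-({[tert-butyl(dimethyl)silyl]oxy}methyl)-3,6-dihydro-2H-pyran-3-ol | CC(C)(C)[Si](C)(C)OC[C@H]1OCC=C[C@@H]1O
F3 | step 3 | tert-butyl(dimethyl)({(2R,3S)-3-[(tributylstannyl)methoxy]-3,6-dihydro-2H-pyran-2-yl}methoxy)silane | CC(C)(C)[Si](C)(C)OC[C@H]1OCC=C[C@@H]1OC[Sn](CCCC)(CCCC)CCCC
F4 | step 3 | [(2S,5S)-2-({[tert-butyl(dimethyl)silyl]oxy}methyl)-5,6-dihydro-2H-pyran-5-yl]methanol (2,5-trans) | CC(C)(C)[Si](C)(C)OC[C@@H]1C=C[C@@H](CO)CO1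
F5 | step 3 | tert-butyl{[(2S,5R)-5-(iodomethyl)-5,6-dihydro-2H-pyran-2-yl]methoxy}dimethylsilane | CC(C)(C)[Si](C)(C)OC[C@@H]1C=C[C@@H](CI)CO1
F6 | step 3 | tert-butyl(dimethyl){[(2S,5R)-5-{[(4-methylphenyl)sulfonyl]methyl}-5,6-dihydro-2H-pyran-2-yl]methoxy}silane | CC(C)(C)[Si](C)(C)OC[C@@H]1C=C[C@@H](CS(=O)(=O)c2ccc(C)cc2)CO1
F7 | step 5 | tert-butyl(dimethyl){[(2S,5R)-5-{[(4-methylphenyl)sulfonyl]methyl}oxan-2-yl]methoxy}silane | CC(C)(C)[Si](C)(C)OC[C@@H]1CC[C@@H](CS(=O)(=O)c2ccc(C)cc2)CO1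
F8 | step 5 | tert-butyl(dimethyl){[(2S,5R)-5-[(3E,7E)-4,8,12-trimethyl-1-(4-methylbenzenesulfonyl)trideca-3,7,11-trien-1-yl]oxan-2-yl]methoxy}silane | CC(C)(C)[Si](C)(C)OC[C@@H]1CC[C@@H](C(C/C=C(\C)CC/C=C(\C)CCC=C(C)C)S(=O)(=O)c2ccc(C)cc2)CO1
F9 | step 5 | tert-butyl(dimethyl){[(2S,5R)-5-[(3E,7E)-4,8,12-trimethyltrideca-3,7,11-trien-1-yl]oxan-2-yl]methoxy}silane | CC(C)(C)[Si](C)(C)OC[C@@H]1CC[C@@H](CC/C=C(\C)CC/C=C(\C)CCC=C(C)C)CO1
F10 | step 9 | tributyl{1-[(2S,5R)-5-[(3E,7E)-4,8,12-trimethyltrideca-3,7,11-trien-1-yl]oxan-2-yl]ethenyl}stannane | C=C([Sn](CCCC)(CCCC)CCCC)[C@@H]1CC[C@@H](CC/C=C(\C)CC/C=C(\C)CCC=C(C)C)CO1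
F11 | step 9 | (2S,5R)-2-(1-iodoethenyl)-5-[(3E,7E)-4,8,12-trimethyltrideca-3,7,11-trien-1-yl]oxane | C=C(I)[C@@H]1CC[C@@H](CC/C=C(\C)CC/C=C(\C)CCC=C(C)C)CO1
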